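**Retrosynthetic overview**

1. Locants C1–C8 are those of the bicyclo[3.2.1]octene core (C1 OMe bridgehead, C2 CH–OAc, C3 C–OMe, C4 =CH, C5 allyl bridgehead, C6 CH–Me, C7 CH–Ar, C8 bridging C=O). O-acetylation and a face-selective 1,2-reduction lead back to the 2,8-dione.
2. Key disconnection: C7–C6 and C8–C5 of the dione are cut together. This opens both rings to an acyclic 2-methoxy dienone that has C1 as its only stereocentre, a benzyl group (C7) and an activated ester (C8).
3. Enabling feature: in the ring C1–C2–C3–C4–C5–C8, C5 is both α to the C8 ketone and γ to the C2(=O)–C3(OMe)=C4 enone, and C6 of the two-carbon bridge is the δ-carbon. The open form is therefore a dienone with an acceptor terminus (C6) and a latent vinylogous enolate carbon (C5). C7 is benzylic to an easily oxidised trimethoxyphenyl ring, so the two electrophilic carbons C6 and C7 can be joined through a radical.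
4. Precursor assembly: aldol condensation (C3=C4) of (E)-2-ethylidenepent-4-enal with a quaternary β-keto ester. That ester comes from enantioselective benzylation (C1–C7, sets C1) of the crossed-Claisen dimer of methoxyacetate (C1–C2).
5. Ring order, forward: the seven-membered carbocycle first (C7–C6), then cyclopentanone and cyclohexenone together by the transannular C5–C8 acylation.

Key step: step 8

Assumption: tert-butyl methoxyacetate and 3,4,5-trimethoxybenzyl bromide are taken as catalogue chemicals, and the enantiomer of the phase-transfer catalyst in step 2 is the one that delivers the (S)-configured product (to be fixed in a scouting run).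

**Step 1**
Reactants: 1 tert-butyl methoxyacetate; 2 methoxyacetyl chloride
Product: 3 tert-butyl 2,4-dimethoxy-3-oxobutanoate
Conditions: LiN(SiMe3)2 (2.1 equiv), THF, −78 °C; then 2, −78 to −40 °C; aq. HCl work-up
Reagents that add atoms: none
Why: Crossed Claisen condensation, in which the lithium enolate of 1 is C-acylated by the acid chloride and the second equivalent of base stores 3 as its enolate so that it is not acylated twice; the new methine centre is enolisable and of no consequence.

**Step 2**
Reactants: 3 tert-butyl 2,4-dimethoxy-3-oxobutanoate; 4 5-(bromomethyl)-1,2,3-trimethoxybenzene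
Product: 5 tert-butyl (2S)-2,4-dimethoxy-3-oxo-2-[(3,4,5-trimethoxyphenyl)methyl]butanoate
Conditions: 3,4,5-trifluorophenyl-NAS bromide (N-spiro binaphthyl quaternary ammonium bromide, 1 mol%) of the handedness that delivers the (2S) product, K2CO3 (solid), toluene, 0 °C
Reagents that add atoms: none
Why: Asymmetric phase-transfer alkylation of an α-substituted β-keto ester (closely precedented for tert-butyl β-keto esters and α-alkoxy malonates), in which the chiral ammonium enolate ion pair exposes one enolate face to the benzyl bromide and so sets the quaternary centre that becomes C1 of the target, while solid carbonate at 0 °C avoids retro-Claisen cleavage.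

**Step 3**
Reactants: 6 pent-4-enal; 7 cyclohexanamine
Product: 8 (1E)-N-cyclohexylpent-4-en-1-imine
Conditions: 4 Å molecular sieves, Et2O, 0 °C to rt
Reagents that add atoms: none
Why: Aldimine formation by condensation, which masks the aldehyde and allows clean α-metalation in the next step; no stereocentre is formed.

**Step 4**
Reactants: 8 (1E)-N-cyclohexylpent-4-en-1-imine; 9 acetaldehyde
Product: 11 (2E)-2-ethylidenepent-4-enal, via hydroxy imine 10 (not isolated)
Conditions: LiN(i-Pr)2, THF, −78 °C; then 9; then aq. oxalic acid, reflux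
Reagents that add atoms: water, O
Why: Directed aza-enolate aldol condensation, in which the lithiated aldimine adds to acetaldehyde without self-condensation and acidic hydrolysis of 10 with loss of water should give the conjugated enal as the thermodynamically preferred E isomer (methyl trans to CHO).

**Step 5**
Reactants: 5 tert-butyl (2S)-2,4-dimethoxy-3-oxo-2-[(3,4,5-trimethoxyphenyl)methyl]butanoate; 11 (2E)-2-ethylidenepent-4-enal
Product: 12 tert-butyl (2S,6E)-5-hydroxy-2,4-dimethoxy-3-oxo-6-(prop-2-en-1-yl)-2-[(3,4,5-trimethoxyphenyl)methyl]oct-6-enoate (mixture of C4/C5 epimers)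
Conditions: LiN(i-Pr)2 (1.05 equiv), THF, −78 °C; then 11; AcOH quench at −78 °C
Reagents that add atoms: none
Why: Kinetic lithium enolate aldol addition, in which the only enolisable position of 5 (the methoxymethyl CH2, C3 of the target) adds 1,2 to the enal; the two new centres are formed without control and are erased in step 6, and the quaternary centre is untouched.

**Step 6**
Reactants: 12 tert-butyl (2S,6E)-5-hydroxy-2,4-dimethoxy-3-oxo-6-(prop-2-en-1-yl)-2-[(3,4,5-trimethoxyphenyl)methyl]oct-6-enoate
Product: 14 tert-butyl (2S,4Z,6E)-2,4-dimethoxy-3-oxo-6-(prop-2-en-1-yl)-2-[(3,4,5-trimethoxyphenyl)methyl]octa-4,6-dienoate, via mesylate 13 (not isolated)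
Conditions: MsCl, Et3N, CH2Cl2, 0 °C; then DBU, rt
Reagents that add atoms: methanesulfonyl chloride, CS(=O)(=O)Cl (its atoms stay only in 13)
Why: Mesylation and E1cB elimination of the β-mesyloxy ketone should give the conjugated 2-methoxy dienone mainly as the more stable 4Z isomer (acyl group trans to the diene), a geometry that does not matter because step 8 equilibrates it, and the tert-butyl ester keeps the molecule inert to base-induced acyl transfer.

**Step 7**
Reactants: 14 tert-butyl (2S,4Z,6E)-2,4-dimethoxy-3-oxo-6-(prop-2-en-1-yl)-2-[(3,4,5-trimethoxyphenyl)methyl]octa-4,6-dienoate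
Product: 16 1,1,1,3,3,3-hexafluoropropan-2-yl (2S,4Z,6E)-2,4-dimethoxy-3-oxo-6-(prop-2-en-1-yl)-2-[(3,4,5-trimethoxyphenyl)methyl]octa-4,6-dienoate, via carboxylic acid 15 (not isolated)
Conditions: TFA, CH2Cl2, 0 °C; evaporate cold; then (CF3)2CHOH, DCC, DMAP (cat.), CH2Cl2, 0 °C
Reagents that add atoms: 1,1,1,3,3,3-hexafluoropropan-2-ol, OC(C(F)(F)F)C(F)(F)F
Why: Acidolysis of the tert-butyl ester and Steglich-type esterification swap the robust ester for an activated ester whose alkoxide is a good leaving group, non-nucleophilic and not oxidisable, with the quaternary β-keto acid 15 esterified cold and at once to forestall decarboxylation; no stereocentre is touched.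

**Step 8**
Reactants: 16 1,1,1,3,3,3-hexafluoropropan-2-yl (2S,4Z,6E)-2,4-dimethoxy-3-oxo-6-(prop-2-en-1-yl)-2-[(3,4,5-trimethoxyphenyl)methyl]octa-4,6-dienoate
Product: 19 (1R,5S,6S,7R)-1,3-dimethoxy-6-methyl-5-(prop-2-en-1-yl)-7-(3,4,5-trimethoxyphenyl)bicyclo[3.2.1]oct-3-ene-2,8-dione, via (4E)-isomer 17 (not isolated), via cycloheptadienolate 18 (not isolated)
Conditions: 3CzClIPN (2,4,6-tri(carbazol-9-yl)-5-chloroisophthalonitrile, 2 mol%), 2,6-lutidine (1.5 equiv), MeCN (0.02 M), blue LEDs (455 nm), rt, Ar
Reagents that add atoms: none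
Why: Proposed new method: the excited cyanoarene photocatalyst equilibrates the geometry of the enone double bond C3=C4 by triplet energy transfer (17 is the isomer that can fold) and oxidises the trimethoxyphenyl ring, the only easily oxidised π-system in 16, to its radical cation, which 2,6-lutidine deprotonates at the benzylic CH2 to give the C7 radical. This nucleophilic radical adds to the electron-poor diene terminus C6 (7-endo-trig closure of the carbocycle C1–C2–C3–C4–C5–C6–C7), and the resulting oxygen-substituted pentadienyl radical is reduced by the photocatalyst radical anion to dienolate 18 (radical–polar crossover), so that the two electrophilic carbons C6 and C7 are joined without external oxidant or reductant. The γ-carbon C5 of 18 then attacks the ester carbonyl C8 across the seven-membered ring (5-exo-trig Dieckmann-type acylation that closes the cyclopentanone C1–C7–C6–C5–C8 and with it the cyclohexenone C1–C2–C3–C4–C5–C8; attack through C3 would need a four-membered ring), and the expelled hexafluoroisopropoxide is protonated by lutidinium. The closest known reaction types are photocatalytic benzylic C–H alkylation of electron-rich alkylarenes with Michael acceptors through arene radical cations and photoredox Giese addition followed by anionic ring closure; new are the 7-endo addition to a dienone terminus and the acylative termination. Stereocontrol comes from C1 alone: in the radical addition the aryl group on C7 should sit anti to the bulky ester on C1 (it ends endo, syn to OMe) and the methyl group on C6, held E on the alkene, anti to the aryl group (trans C6/C7; a 6Z isomer formed by energy transfer would carry its methyl inside the fold and should react far more slowly), while C5 can be acylated only on the face that carries C8. The step needs hole formation at the arene and not at an alkene (the dienone is electron-poor, the allyl group unactivated), attack at C6 and not C4 (5-endo closure, less delocalised radical) and acylation faster than protonation of 18 (activated ester held next to C5, lutidinium present only in trace), and the catalyst triplet energy is chosen high enough for the acyclic dienone but too low for the rigid enone of 19.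

**Step 9**
Reactants: 19 (1R,5S,6S,7R)-1,3-dimethoxy-6-methyl-5-(prop-2-en-1-yl)-7-(3,4,5-trimethoxyphenyl)bicyclo[3.2.1]oct-3-ene-2,8-dione
Product: 20 (1S,2R,5S,6S,7R)-2-hydroxy-1,3-dimethoxy-6-methyl-5-(prop-2-en-1-yl)-7-(3,4,5-trimethoxyphenyl)bicyclo[3.2.1]oct-3-en-8-one (core numbered as in the target)
Conditions: NaBH4 (1.0 equiv), CeCl3·7H2O (1.1 equiv), MeOH, −78 °C
Reagents that add atoms: none
Why: Luche 1,2-reduction, in which the cerium-activated enone carbonyl C2 should be reduced in preference to the C8 ketone flanked by two fully substituted bridgeheads, and hydride should arrive on the face syn to the C8 bridge because the other face is blocked by the endo aryl group on C7, which places the new hydroxyl endo (2R).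

**Step 10**
Reactants: 20 (1S,2R,5S,6S,7R)-2-hydroxy-1,3-dimethoxy-6-methyl-5-(prop-2-en-1-yl)-7-(3,4,5-trimethoxyphenyl)bicyclo[3.2.1]oct-3-en-8-one
Product: 21 (1S,2R,5S,6S,7R)-1,3-dimethoxy-6-methyl-8-oxo-5-(prop-2-en-1-yl)-7-(3,4,5-trimethoxyphenyl)bicyclo[3.2.1]oct-3-en-2-yl acetate
Conditions: Ac2O, pyridine, DMAP (cat.), CH2Cl2, rt
Reagents that add atoms: acetic anhydride, CC(=O)OC(C)=O
Why: DMAP-catalysed O-acylation of the secondary alcohol with retention at C2 gives the target acetate.

**Compound list**

1 | tert-butyl methoxyacetate | COCC(=O)OC(C)(C)C | starting material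
2 | methoxyacetyl chloride | COCC(=O)Cl | starting material
3 | tert-butyl 2,4-dimethoxy-3-oxobutanoate | COCC(=O)C(OC)C(=O)OC(C)(C)C | intermediate
4 | 5-(bromomethyl)-1,2,3-trimethoxybenzene | COc1cc(CBr)cc(OC)c1OC | starting material
5 | tert-butyl (2S)-2,4-dimethoxy-3-oxo-2-[(3,4,5-trimethoxyphenyl)methyl]butanoate | COCC(=O)[C@](OC)(C(=O)OC(C)(C)C)Cc1cc(OC)c(OC)c(OC)c1 | intermediate
6 | pent-4-enal | C=CCCC=O | starting material
7 | cyclohexanamine | NC1CCCCC1 | starting material
8 | (1E)-N-cyclohexylpent-4-en-1-imine | C=CCC/C=N/C1CCCCC1 | intermediate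
9 | acetaldehyde | CC=O | starting material
10 | 3-[(E)-(cyclohexylimino)methyl]hex-5-en-2-ol (formed as its lithium alkoxide, diastereomer mixture) | CC(O)C(CC=C)/C=N/C1CCCCC1 | intermediate
11 | (2E)-2-ethylidenepent-4-enal | C/C=C(/C=O)CC=C | intermediate
12 | tert-butyl (2S,6E)-5-hydroxy-2,4-dimethoxy-3-oxo-6-(prop-2-en-1-yl)-2-[(3,4,5-trimethoxyphenyl)methyl]oct-6-enoate (C4/C5 epimers) | C/C=C(CC=C)/C(O)C(OC)C(=O)[C@](OC)(C(=O)OC(C)(C)C)Cc1cc(OC)c(OC)c(OC)c1 | intermediate
13 | tert-butyl (2S,6E)-5-(methanesulfonyloxy)-2,4-dimethoxy-3-oxo-6-(prop-2-en-1-yl)-2-[(3,4,5-trimethoxyphenyl)methyl]oct-6-enoate | C/C=C(CC=C)/C(OS(C)(=O)=O)C(OC)C(=O)[C@](OC)(C(=O)OC(C)(C)C)Cc1cc(OC)c(OC)c(OC)c1 | intermediate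
14 | tert-butyl (2S,4Z,6E)-2,4-dimethoxy-3-oxo-6-(prop-2-en-1-yl)-2-[(3,4,5-trimethoxyphenyl)methyl]octa-4,6-dienoate | C/C=C(CC=C)/C=C(OC)/C(=O)[C@](OC)(C(=O)OC(C)(C)C)Cc1cc(OC)c(OC)c(OC)c1 | intermediate
15 | (2S,4Z,6E)-2,4-dimethoxy-3-oxo-6-(prop-2-en-1-yl)-2-[(3,4,5-trimethoxyphenyl)methyl]octa-4,6-dienoic acid | C/C=C(CC=C)/C=C(OC)/C(=O)[C@](OC)(C(=O)O)Cc1cc(OC)c(OC)c(OC)c1 | intermediate
16 | 1,1,1,3,3,3-hexafluoropropan-2-yl (2S,4Z,6E)-2,4-dimethoxy-3-oxo-6-(prop-2-en-1-yl)-2-[(3,4,5-trimethoxyphenyl)methyl]octa-4,6-dienoate | C/C=C(CC=C)/C=C(OC)/C(=O)[C@](OC)(C(=O)OC(C(F)(F)F)C(F)(F)F)Cc1cc(OC)c(OC)c(OC)c1 | intermediate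
17 | 1,1,1,3,3,3-hexafluoropropan-2-yl (2S,4E,6E)-2,4-dimethoxy-3-oxo-6-(prop-2-en-1-yl)-2-[(3,4,5-trimethoxyphenyl)methyl]octa-4,6-dienoate | C/C=C(CC=C)/C=C(OC)\C(=O)[C@](OC)(C(=O)OC(C(F)(F)F)C(F)(F)F)Cc1cc(OC)c(OC)c(OC)c1 | intermediate
18 | 1,1,1,3,3,3-hexafluoropropan-2-yl (1S,6S,7R)-1,3-dimethoxy-6-methyl-2-oxido-5-(prop-2-en-1-yl)-7-(3,4,5-trimethoxyphenyl)cyclohepta-2,4-diene-1-carboxylate (dienolate anion) | C=CCC1=CC(OC)=C([O-])[C@](OC)(C(=O)OC(C(F)(F)F)C(F)(F)F)[C@@H](c2cc(OC)c(OC)c(OC)c2)[C@@H]1C | intermediate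
19 | (1R,5S,6S,7R)-1,3-dimethoxy-6-methyl-5-(prop-2-en-1-yl)-7-(3,4,5-trimethoxyphenyl)bicyclo[3.2.1]oct-3-ene-2,8-dione | C=CC[C@]12C=C(OC)C(=O)[C@](OC)(C1=O)[C@@H](c1cc(OC)c(OC)c(OC)c1)[C@@H]2C | intermediate
20 | (1S,2R,5S,6S,7R)-2-hydroxy-1,3-dimethoxy-6-methyl-5-(prop-2-en-1-yl)-7-(3,4,5-trimethoxyphenyl)bicyclo[3.2.1]oct-3-en-8-one | C=CC[C@]12C=C(OC)[C@@H](O)[C@](OC)(C1=O)[C@@H](c1cc(OC)c(OC)c(OC)c1)[C@@H]2C | intermediate
21 | (1S,2R,5S,6S,7R)-1,3-dimethoxy-6-methyl-8-oxo-5-(prop-2-en-1-yl)-7-(3,4,5-trimethoxyphenyl)bicyclo[3.2.1]oct-3-en-2-yl acetate | C=CC[C@]12C=C(OC)[C@@H](OC(C)=O)[C@](OC)(C1=O)[C@@H](c1cc(OC)c(OC)c(OC)c1)[C@@H]2C | target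

**Step count and risks**

Total steps: 10. Longest linear sequence: 8 (steps 1, 2, 5, 6, 7, 8, 9, 10).

Steps most likely to fail:

1. Step 8 (Proposed new method). What may go wrong: back electron transfer outrunning the benzylic deprotonation of the arene radical cation; dimerisation of the C7 radical before the slow 7-endo closure; parking of the (4E)-isomer as its 2H-pyran valence isomer; protonation of the dienolate before it is acylated. Fallback, from 16 back to 19: the radical and polar stages are separated and each is run as a known reaction type. Irradiation of 16 with the same photocatalyst and 2,6-lutidine, with 2,4,6-triisopropylbenzenethiol (10 mol%) added as hydrogen-atom donor (photocatalytic benzylic C–H hydroalkylation of a Michael acceptor), should stop the sequence after the 7-endo addition by hydrogen-atom transfer to the dienyl radical. This gives the neutral cycloheptenone 1,1,1,3,3,3-hexafluoropropan-2-yl (1S,6R,7R)-1,3-dimethoxy-6-methyl-2-oxo-5-(prop-2-en-1-yl)-7-(3,4,5-trimethoxyphenyl)cyclohept-3-ene-1-carboxylate F1 (C5 epimers, or its β,γ-unsaturated isomer; both lead to the same dienolate). DBU in MeCN at 0 °C then removes the γ-proton at C5, and the transannular Dieckmann-type acylation should close the bicycle to 19.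

2. Step 2. What may go wrong: poor facial discrimination in the acyclic enolate ion pair (low enantioselectivity), or base-induced retro-Claisen cleavage of the product. Fallback, from 3 back to 5: 3 is benzylated with 4 without chiral catalyst (K2CO3, Bu4NBr, acetone, rt) to give racemic tert-butyl 2,4-dimethoxy-3-oxo-2-[(3,4,5-trimethoxyphenyl)methyl]butanoate F2. The (S)-enantiomer 5 is then isolated by preparative chromatography on a chiral stationary phase, so the catalytic asymmetric step is replaced by a resolution.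

3. Step 9. What may go wrong: hydride delivery to the strained bridging C8 carbonyl in competition with the enone carbonyl, or over-reduction. Fallback, from 19 back to 21: both carbonyls are reduced on purpose (NaBH4 in excess, CeCl3·7H2O, MeOH, 0 °C) to give (1R,2R,5S,6S,7R)-1,3-dimethoxy-6-methyl-5-(prop-2-en-1-yl)-7-(3,4,5-trimethoxyphenyl)bicyclo[3.2.1]oct-3-ene-2,8-diol F3 (configuration at C8 not defined). Ac2O (1 equiv) in pyridine at 0 °C should acylate the less hindered allylic C2 hydroxyl and leave the C8 carbinol, which lies between two quaternary carbons, to give (1R,2R,5S,6S,7R)-8-hydroxy-1,3-dimethoxy-6-methyl-5-(prop-2-en-1-yl)-7-(3,4,5-trimethoxyphenyl)bicyclo[3.2.1]oct-3-en-2-yl acetate F4. Oxidation of the remaining alcohol with DMP (1,1,1-triacetoxy-1,1-dihydro-1,2-benziodoxol-3(1H)-one) in CH2Cl2 returns to 21.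

**Further compounds**

F1 | step 8 | 1,1,1,3,3,3-hexafluoropropan-2-yl (1S,6R,7R)-1,3-dimethoxy-6-methyl-2-oxo-5-(prop-2-en-1-yl)-7-(3,4,5-trimethoxyphenyl)cyclohept-3-ene-1-carboxylate | C=CCC1C=C(OC)C(=O)[C@](OC)(C(=O)OC(C(F)(F)F)C(F)(F)F)[C@@H](c2cc(OC)c(OC)c(OC)c2)[C@@H]1C
F2 | step 2 | racemic tert-butyl 2,4-dimethoxy-3-oxo-2-[(3,4,5-trimethoxyphenyl)methyl]butanoate | COCC(=O)C(OC)(C(=O)OC(C)(C)C)Cc1cc(OC)c(OC)c(OC)c1
F3 | step 9 | (1R,2R,5S,6S,7R)-1,3-dimethoxy-6-methyl-5-(prop-2-en-1-yl)-7-(3,4,5-trimethoxyphenyl)bicyclo[3.2.1]oct-3-ene-2,8-diol | C=CC[C@]12C=C(OC)[C@@H](O)[C@](OC)(C1O)[C@@H](c1cc(OC)c(OC)c(OC)c1)[C@@H]2C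
F4 | step 9 | (1R,2R,5S,6S,7R)-8-hydroxy-1,3-dimethoxy-6-methyl-5-(prop-2-en-1-yl)-7-(3,4,5-trimethoxyphenyl)bicyclo[3.2.1]oct-3-en-2-yl acetate | C=CC[C@]12C=C(OC)[C@@H](OC(C)=O)[C@](OC)(C1O)[C@@H](c1cc(OC)c(OC)c(OC)c1)[C@@H]2C
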